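**Plan**

- Numbering: pyrrole N1, aminal CH C6, urea N7, urea C8(=O), urea N9, quaternary aminal C10, CH2 groups C11–C13, lactam N14. Rings: A pyrrole, B six-membered lactam, C pyrrolidine, D cyclic urea.
- Enabling feature: C6 (aldehyde level) and C10 (ketone level) are the two carbons of a 1,2-dicarbonyl unit, each masked by two nitrogens (C6 by N1 and N7, C10 by N9 and N14), as in a glycoluril.
- Retrosynthesis: the four aminal bonds C6–N7, C10–N9, C10–N14 and C6–N1 are cut together, giving ketoaldehyde 7 and urea 8. Compound 7 is then cut at C6–C10 (diazo carbon on an acid carbonyl) and at the amide bond N14–C(=O), giving 4-aminobutanoic acid 1, trichloroacetylpyrrole 2 and (trimethylsilyl)diazomethane 4.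
- Forward: ring A is bought; the chain is joined by amide formation, extended by one carbon to the diazoketone and oxidised to the ketoaldehyde. Rings D, C and B then close in that order in one flask.
- Stereochemistry: C10 (R) is set by the chiral Brønsted acid during the N14 closure. C6 (S) follows from C10 because rings B and D can only be cis-fused.

Key step: step 4

Assumption: the sense of induction of the chiral acid cannot be derived from precedent; the (S,S)-catalyst is written, and its (R,R)-enantiomer is used instead should a first run deliver the mirror image.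

**Route**

Step 1
Reactants: 1 4-aminobutanoic acid; 2 2,2,2-trichloro-1-(4,5-dibromo-1H-pyrrol-2-yl)ethanone
Product: 3 4-[(4,5-dibromo-1H-pyrrole-2-carbonyl)amino]butanoic acid
Conditions: Et3N (2.5 equiv), DMF, rt → 40 °C; 1 M HCl work-up
Reagents that add atoms: none
Why: The free amine of the carboxylate salt attacks the trichloroacetyl carbonyl and trichloromethanide leaves as chloroform (haloform-type amide formation with a trichloroacetylpyrrole), so no coupling reagent is needed and the carboxylate and the pyrrole N–H stay untouched.

Step 2
Reactants: 3 4-[(4,5-dibromo-1H-pyrrole-2-carbonyl)amino]butanoic acid; 4 (trimethylsilyl)diazomethane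
Product: 6 4,5-dibromo-N-(5-diazo-4-oxopentyl)-1H-pyrrole-2-carboxamide, via mixed ethyl carbonic anhydride 5 (not isolated)
Conditions: ClCO2Et (1.05 equiv), Et3N (1.05 equiv), THF, −15 °C; then TMSCHN2 (2 equiv), MeCN, 0 → 4 °C; AcOH quench
Reagents that add atoms: ethyl chloroformate, CCOC(=O)Cl (its atoms remain only in intermediate 5)
Why: Ethyl chloroformate converts the acid into mixed carbonic anhydride 5, which C-acylates (trimethylsilyl)diazomethane with loss of the silyl group (first stage of an Arndt–Eistert sequence in its TMSCHN2 variant); the amide and pyrrole N–H groups should be neither acylated at −15 °C nor methylated in the absence of methanol.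

Step 3
Reactants: 6 4,5-dibromo-N-(5-diazo-4-oxopentyl)-1H-pyrrole-2-carboxamide
Product: 7 4,5-dibromo-N-(4,5-dioxopentyl)-1H-pyrrole-2-carboxamide
Conditions: DMDO (1.1 equiv, acetone solution), acetone, −78 → 0 °C; evaporate cold, use at once
Reagents that add atoms: dimethyldioxirane, CC1(C)OO1
Why: The dioxirane transfers oxygen to the nucleophilic diazo carbon and dinitrogen is lost (known dioxirane oxidation of α-diazoketones to α-ketoaldehydes); the electron-poor 2-acyl-4,5-dibromopyrrole should react far more slowly than the diazo carbon at low temperature, and the crude ketoaldehyde, in equilibrium with its hydrate and its N14–C10 cyclic hemiaminal, is carried on directly.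

Step 4
Reactants: 7 4,5-dibromo-N-(4,5-dioxopentyl)-1H-pyrrole-2-carboxamide; 8 urea
Product: 11 dibromophakellstatin (6S,10R), via dihydroxyimidazolidinone adduct 9 (not isolated), via (10R)-spiro hemiaminal 10 (not isolated)
Conditions: urea (1.1 equiv), MeCN, rt; then (S,S)-imidodiphosphoric acid from 3,3′-bis(2,4,6-triethylphenyl)-BINOL (10 mol %), CHCl3/MeCN 9:1, 5 Å MS, 0 °C → rt; Et3N quench; chromatography, recrystallisation
Reagents that add atoms: none
Why: Proposed new method: urea adds reversibly to both carbonyl groups of 7 and ring D closes by 5-exo-trig addition of the second urea nitrogen to give diol 9; the chiral acid then ionises the tertiary C10–OH to an N-acyliminium ion (C10=N9) paired with the confined anion, amide N14 captures it in a 5-exo-trig closure of ring C (spiro hemiaminal 10), and a second ionisation at C6 gives the C6=N7 acyliminium ion, which pyrrole N1–H, hydrogen-bonded to the anion, captures in a 6-exo-trig closure of ring B. The closest known reaction types are acid-catalysed glycoluril formation from 1,2-dicarbonyl compounds and ureas, chiral phosphoric acid catalysed condensation of glyoxals with ureas, chiral acid catalysed cyclic aminal formation from amides and iminium ions, and the N14-to-C10 then N1-to-C6 closures of oxidative (Büchi-type) cyclisations of 4-alkylimidazole precursors in this alkaloid family. C10 (R) is set under catalyst control, because N14 is delivered to one face of the ion-paired C10=N9 ion inside the chiral pocket; C6 (S) is set under substrate control, because rings B and D can only be cis-fused and N1 therefore reaches the planar C6 cation only on the face that carries N14. The step needs enantiofacial selectivity at C10, chemoselectivity for N14 capture over loss of the C6 proton from the C10 cation (which would tautomerise to the 5-alkylhydantoin), and N1 over C3 selectivity of the pyrrole; the first rests on the tight ion pair in a weakly polar medium, the second on the intramolecular 5-exo capture at low temperature with sieves, and the third on the deactivation of C3 by the acyl group and both bromine atoms while N1–H is activated by the basic anion. All events before the second C–N bond at each carbon are reversible, so hydrates, mis-added urea and C6 epimers of 10 should return to the productive path, and the reaction is quenched at full conversion so that the finished aminals do not re-ionise.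

**Compound list**

1 | 4-aminobutanoic acid | NCCCC(=O)O | starting material
2 | 2,2,2-trichloro-1-(4,5-dibromo-1H-pyrrol-2-yl)ethanone | O=C(c1cc(Br)c(Br)[nH]1)C(Cl)(Cl)Cl | starting material
3 | 4-[(4,5-dibromo-1H-pyrrole-2-carbonyl)amino]butanoic acid | O=C(O)CCCNC(=O)c1cc(Br)c(Br)[nH]1 | intermediate
4 | (trimethylsilyl)diazomethane | C[Si](C)(C)C=[N+]=[N-] | starting material
5 | mixed ethyl carbonic anhydride of acid 3 (formed in the flask) | CCOC(=O)OC(=O)CCCNC(=O)c1cc(Br)c(Br)[nH]1 | intermediate
6 | 4,5-dibromo-N-(5-diazo-4-oxopentyl)-1H-pyrrole-2-carboxamide | [N-]=[N+]=CC(=O)CCCNC(=O)c1cc(Br)c(Br)[nH]1 | intermediate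
7 | 4,5-dibromo-N-(4,5-dioxopentyl)-1H-pyrrole-2-carboxamide | O=CC(=O)CCCNC(=O)c1cc(Br)c(Br)[nH]1 | intermediate
8 | urea | NC(N)=O | starting material
9 | 4,5-dibromo-N-[3-(4,5-dihydroxy-2-oxoimidazolidin-4-yl)propyl]-1H-pyrrole-2-carboxamide, mixture of diastereomers (formed in the flask) | O=C1NC(O)C(O)(CCCNC(=O)c2cc(Br)c(Br)[nH]2)N1 | intermediate
10 | (5R)-6-(4,5-dibromo-1H-pyrrole-2-carbonyl)-4-hydroxy-1,3,6-triazaspiro[4.4]nonan-2-one, spiro carbon = C10 (R), both epimers at the carbinol carbon C6 (formed in the flask) | O=C1NC(O)[C@]2(CCCN2C(=O)c2cc(Br)c(Br)[nH]2)N1 | intermediate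
11 | dibromophakellstatin, (6S,10R), rings B/D cis-fused | O=C1N[C@H]2n3c(cc(Br)c3Br)C(=O)N3CCC[C@]23N1 | target

**Totals**

Total step count: 4. Longest linear sequence: 4 steps (1 or 2 → 3 → 6 → 7 → 11).

**Steps most likely to fail**

1. Step 4. Three processes may defeat the cascade:
   - the C10 cation may lose the C6 proton and drain into the hydantoin;
   - the final N1 closure may stall at the spiro stage or compete with attack through pyrrole C3;
   - the small, polar, urea-buffered ion pair may give poor enantiofacial discrimination.

   Fallback with known chemistry, setting out from diazoketone 6 and returning at 11: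
   - HBr (48 % aq.) in THF at 0 °C should give N-(5-bromo-4-oxopentyl)-4,5-dibromo-1H-pyrrole-2-carboxamide F1.
   - NaN3 in DMF should give N-(5-azido-4-oxopentyl)-4,5-dibromo-1H-pyrrole-2-carboxamide F2.
   - Staudinger reduction (PPh3, THF, then 1 M HCl) should give N-(5-amino-4-oxopentyl)-4,5-dibromo-1H-pyrrole-2-carboxamide hydrochloride F3.
   - KOCN in water at 60 °C should give, by ureido ketone formation and cyclodehydration, 4,5-dibromo-N-[3-(2-oxo-2,3-dihydro-1H-imidazol-4-yl)propyl]-1H-pyrrole-2-carboxamide F4.
   - Büchi-type oxidative cyclisation (NBS, TFA, then Et3N) should give racemic dibromophakellstatin F5: bromination at C6, N14 closure at C10, then base-induced N1 closure at C6.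
   - Preparative HPLC on a chiral stationary phase then gives 11.

2. Step 3. The dioxirane may over-oxidise the pyrrole ring, or the hydrated ketoaldehyde may oligomerise during the oxidation and concentration. Fallback, setting out from 6 and returning at 7: acid hydrolysis of the diazo group (aq. H2SO4, dioxane, 50 °C) should give 4,5-dibromo-N-(5-hydroxy-4-oxopentyl)-1H-pyrrole-2-carboxamide F6. Oxidation of its primary α-ketol hydroxyl with IBX in EtOAc at 70 °C, followed by filtration, should then give 7 without a free electrophilic oxygen-transfer agent.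

3. Step 2. The activated γ-amido acid may close onto N14 to the N-acylpyrrolidinone faster than the mixed anhydride acylates the weakly nucleophilic silyl diazomethane. Fallback, setting out from 2 and returning at 7 (it bypasses steps 2 and 3), with the two-carbon unit brought in as an alkene on the amine:
   - 2 with pent-4-en-1-amine (Et3N, MeCN, rt) should give 4,5-dibromo-N-(pent-4-en-1-yl)-1H-pyrrole-2-carboxamide F7.
   - Upjohn dihydroxylation (cat. K2OsO4, NMO, acetone/H2O) should give racemic 4,5-dibromo-N-(4,5-dihydroxypentyl)-1H-pyrrole-2-carboxamide F8.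
   - Double Swern oxidation ((COCl)2, DMSO, Et3N, CH2Cl2, −78 °C) should give 7.

Further compounds
F1 | step 4 | N-(5-bromo-4-oxopentyl)-4,5-dibromo-1H-pyrrole-2-carboxamide | O=C(CBr)CCCNC(=O)c1cc(Br)c(Br)[nH]1
F2 | step 4 | N-(5-azido-4-oxopentyl)-4,5-dibromo-1H-pyrrole-2-carboxamide | [N-]=[N+]=NCC(=O)CCCNC(=O)c1cc(Br)c(Br)[nH]1
F3 | step 4 | N-(5-amino-4-oxopentyl)-4,5-dibromo-1H-pyrrole-2-carboxamide hydrochloride | Cl.NCC(=O)CCCNC(=O)c1cc(Br)c(Br)[nH]1
F4 | step 4 | 4,5-dibromo-N-[3-(2-oxo-2,3-dihydro-1H-imidazol-4-yl)propyl]-1H-pyrrole-2-carboxamide | O=C1NC=C(CCCNC(=O)c2cc(Br)c(Br)[nH]2)N1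
F5 | step 4 | racemic dibromophakellstatin (6S*,10R*, cis-fused) | O=C1NC2n3c(cc(Br)c3Br)C(=O)N3CCCC23N1
F6 | step 3 | 4,5-dibromo-N-(5-hydroxy-4-oxopentyl)-1H-pyrrole-2-carboxamide | O=C(CO)CCCNC(=O)c1cc(Br)c(Br)[nH]1
F7 | step 2 | 4,5-dibromo-N-(pent-4-en-1-yl)-1H-pyrrole-2-carboxamide | C=CCCCNC(=O)c1cc(Br)c(Br)[nH]1
F8 | step 2 | 4,5-dibromo-N-(4,5-dihydroxypentyl)-1H-pyrrole-2-carboxamide (racemic) | OCC(O)CCCNC(=O)c1cc(Br)c(Br)[nH]1
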